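## Structural features

The target is (5R,6S,6'R)-5,6-epoxy-5,6-dihydro-β,ε-carotene (C40H56O). Two trimethylated six-membered rings are joined through C6 and C6' by an all-E chain of eighteen carbons with nine conjugated double bonds and four methyl branches (C9, C13, C13', C9'). Ring A (primed locants) is a cyclohexene with its alkene at C4'=C5'; its only stereocentre, C6', is a tertiary CH between the quaternary C1', the ring alkene carbon C5' and the chain alkene C7'=C8'. Ring B is a cyclohexane fused to an oxirane across C5–C6, so two contiguous, fully substituted stereocentres sit next to the quaternary C1, and C6 is also the first atom of the polyene (a vinyl oxirane). The two stereogenic regions are about twenty bonds apart and cannot influence each other, so each must be set by its own reagent-controlled step. The fragile elements are the polyene (light, oxygen, acid, E/Z drift), the vinyl oxirane (opened or rearranged to the 5,8-furanoid ether by traces of acid) and C6', whose doubly allylic hydrogen is lost or scrambled by a neighbouring cation, carbanion or carbonyl group. The real difficulty is to make C6' as one enantiomer while the ring alkene stays out of conjugation, and to carry an acid-labile enantiopure oxirane through the polyene assembly. The key step exploits the position of C6' between C4'=C5' and C7'=C8': with the ring alkene moved to C5'=C6' and a leaving group on C4', C6' becomes the γ-carbon of an allylic electrophile that a C7' alkenyl nucleophile attacks with transposition.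

## Logic of the disconnections

36 is cut at the central C15=C15' double bond into 21 and 34. This gives two C20 halves of equal size, each holding one stereogenic region. The acid-labile oxirane sits on the electrophilic half, so the acid needed to make the phosphonium salt only meets the oxirane-free half. The forward olefination must leave C6' and the oxirane untouched and must allow Z-to-E equilibration at the new bond.

34 is traced through 32 to 30 and 26 (cut at C11=C12), and 30 through 28 to 25 and 26 (cut at C7=C8). The same five-carbon reagent is used twice, and the formyl carbon of 25 sits on a quaternary carbon that cannot epimerise. The forward steps need E selectivity at the new bonds, hydride reduction of a nitrile next to a vinyl oxirane, and non-acidic hydrolysis.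

25 comes from 24 by oxidation, and 24 from 23 by removing the C5–O and C6–O bonds; 23 is one reduction from 22. The C7 hydroxyl makes the tetrasubstituted ring alkene a substrate for a hydroxyl-directed, reagent-controlled oxygen transfer that sets both oxirane stereocentres at once from an achiral precursor. The demand is face selection on a tetrasubstituted alkene.

21 is traced to 20 (C15'–P) and 20 to 17 through 18 and 19 (C14'–C15' and C13'–CH3). Methylmetalation of a terminal alkyne installs the methyl branch and the E trisubstituted alkene together, and a one-carbon electrophile supplies C15'. The forward steps need regio- and syn-selective carbometalation and a salt formation that does not remove the C6' hydrogen.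

17 is traced through 16 to 14 and 5, via 15 (C10'–C11' and C9'–CH3). 5 delivers four carbons with a defined E alkene and a masked terminal alkyne for the next round. The coupling must be stereoretentive at both partners.

14 is traced through 13 to 9 and 11 by cutting C6'–C7'; this is the key disconnection. The hard stereocentre C6' is exchanged for a carbinol stereocentre at C4', which a ketone reduction sets reliably. The enyne nucleophile brings C7' to C10' at the final oxidation level, so C6' is never adjacent to a carbonyl group. The forward step must be γ-selective and anti-stereospecific at a carbon next to a quaternary centre, and must keep the alkenyl geometry.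

9 is cut at the ester C–O bond into 7 and 8, and 7 is the reduction product of 6. The demand is an enantioselective 1,2-reduction of a cyclic enone.

5, which also supplies 11 through 10, is traced through 4 to 3 (C–I and C–H across the terminal alkyne) and 3 through 2 to 1 (C–Si). Syn hydrometalation fixes the E geometry, and 1 is a stable commercial solid. The forward steps need clean monodesilylation and addition only to the terminal alkyne.

## Other disconnections considered

Alternative 1: The cut removes the C5–C6 and C6–O bonds, so ring B and the oxirane would form together from the open-chain chloro keto ester A1 by an intramolecular Darzens condensation to the epoxy ester A2. In the forward step a hindered base would generate the ester enolate of A1, which adds to the C5 ketone (6-exo-trig aldol closing the carbocycle); the tertiary alkoxide then displaces chloride (3-exo-tet).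
- In favour: two bonds, two rings and both oxirane stereocentres arise in one operation. Cis fusion is the only possible outcome. The chloride-bearing centre is planarised on enolisation, so racemic A1 is no handicap for relative configuration. The ester of A2 is at an oxidation level that leads directly to 24 or 25.
- Against: nothing in A1 distinguishes the two ketone faces, so A2 would be racemic unless a chiral base, counter-ion or ester auxiliary could control an aldol between a neopentyl, fully substituted enolate and a ketone, a case without dependable precedent. The ketone α-hydrogens are more accessible than the C6 hydrogen next to the quaternary carbon, so wrong-site enolisation, retro-aldol and intermolecular condensation would compete. A1 itself would take several steps.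
- Comparison: it addresses only the oxirane end and leaves C6' unsolved. Its asymmetric induction would be external and act on a reversible aldol, whereas the chosen plan uses an oxygen transfer of predictable sense for the oxirane and a stereospecific transfer for C6'. In bond economy for ring B it is the better of the two. In downstream handling A2 is the equal of 24. In overall step count and enantiocontrol it is expected to be the weaker.

Alternative 2: The cut is C1'–C6': ring A would come from the achiral (E)-geranyl phenyl sulfone A3 by an enantioselective proton-initiated cyclisation to α-cyclogeranyl phenyl sulfone A4. In the forward step SnCl4 bound to one enantiomer of a monobenzylated 1,1'-binaphthalene-2,2'-diol (a Lewis-acid-assisted Brønsted acid) would protonate the terminal alkene, the internal alkene would attack the tertiary cation through a chair-like transition state, and loss of the C4' proton would end the sequence.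
- In favour: A3 is one step from commercial material, and ring, C–C bond and C6' stereocentre are made together. The sulfone at C7' is a ready carbanion handle for a Julia-type chain attachment and does not make C6' acidic; on this point it is the equal of the chosen plan. Two steps to a C6'-defined ring is better than the five steps (1 to 5) needed for 13.
- Against: face selection occurs at protonation of an alkene remote from the stereocentre being formed and is relayed only by transition-state folding. Monocyclisations that end by proton loss are the weak cases of this class of acid. Three alkene positions can result (C4'=C5', C5'=C6', exocyclic), the C5'=C6' isomer being achiral and the isomers hard to separate. The sulfonylmethyl group deactivates the nucleophilic alkene. The SnCl4 complex is used in stoichiometric amount. The later Julia union with a polyenal adds an elimination step and an E/Z question.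
- Comparison: A4 carries one chain carbon, whereas 13 carries four at the final oxidation level. The chosen anti SN2' step dictates the alkene position by mechanism and relays a reliably set carbinol centre, so it is better in regiochemical and stereochemical certainty. The alternative is better in step count for the ring fragment and avoids a stoichiometric amount of CuBr·SMe2. Once the Julia sequence and isomer separation are counted, overall step economy is expected to be about equal.

Alternative 3: The cut removes the C5–O and C6–O bonds: β-cyclogeraniol A5 (the same compound as 23) would be epoxidised with Ti(OiPr)4, D-(−)-diethyl tartrate and t-BuOOH to the epoxy alcohol A6 (the same compound as 24). The C7 hydroxyl anchors the alkene to the chiral complex formed from Ti(OiPr)4 and the tartrate, and the D-tartrate selects the face that gives the (5R,6R) oxirane.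
- In favour: the sense is predictable, both stereocentres are set in one catalytic step, the substrate is achiral and cheap, and the product keeps the C7 hydroxyl for chain extension.
- Against: tetrasubstituted alkenes react slowly, and the epoxy alcohol is sensitive to the Lewis-acidic Ti(OiPr)4. As the organising step of a route it fixes only the oxirane end.
- Comparison: it does not compete with the chosen key step but complements it. The chosen route uses this very transformation as step 12, so on the oxirane stereocentres and on step economy for ring B it is exactly the equal of the chosen plan, and it is better than Alternative 1 in enantiocontrol. As the strategic centre it is weaker, because the harder problem, a doubly allylic C6' with the alkene held at C4'=C5', would still have to be solved by other means.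

Key step: step 5

Remarks on the chemistry:
- Locants follow carotenoid numbering, unprimed for the oxirane half and primed for the ε half.
- The stereochemical chain is self-consistent: an (R)-carbinol at C4' with anti SN2' attack gives (R)-C6' as in the target, and the oxirane is (5R,6S).
- The alkenylmagnesium bromide 11 is drawn from the iodide 5 and not from an enynyl chloride: a vinylic C–Cl bond does not undergo clean halogen–metal exchange, and strong bases dehydrochlorinate chloroenynes to diynes. 5 also serves as the electrophile of step 7.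
- The two olefinations with 26 use different bases: NaH at room temperature for the hindered, non-enolisable 25, and LiN(SiMe3)2 at low temperature for the vinylogously enolisable polyenal 30.
- Assumption: 1, 6, 8, 22 and 26 (sold as an E/Z mixture) are purchased.

## Steps

Step 1
Reactants: 1 1,4-bis(trimethylsilyl)buta-1,3-diyne
Product: 3 buta-1,3-diyn-1-yl(trimethyl)silane, via lithium silylbutadiynide 2 (not isolated)
Conditions: MeLi·LiBr (1.05 equiv), Et2O, 0 °C to rt; then aq. NH4Cl, 0 °C; dried Et2O solution carried on without concentration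
Reagents that add atoms: none
Why: Nucleophilic desilylation: methyllithium attacks one silicon of the symmetric diyne and the conjugated acetylide 2 resists a second attack; protonation gives the terminal diyne, which is kept in solution because it is volatile and should not be handled neat.

Step 2
Reactants: 3 buta-1,3-diyn-1-yl(trimethyl)silane
Product: 5 [(E)-4-iodobut-3-en-1-yn-1-yl]trimethylsilane, via alkenylzirconocene chloride 4 (not isolated)
Conditions: Cp2Zr(H)Cl (1.1 equiv), THF, rt, dark; then I2 (1.1 equiv), 0 °C
Reagents that add atoms: iodine, II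
Why: Hydrozirconation adds Zr–H syn across the unhindered terminal alkyne with zirconium on the terminal carbon, and iodinolysis of the C–Zr bond goes with retention, so only the E iodide should form; the silylated alkyne is too hindered to react.

Step 3
Reactants: 6 2,4,4-trimethylcyclohex-2-en-1-one
Product: 7 (1R)-2,4,4-trimethylcyclohex-2-en-1-ol
Conditions: (S)-B-methyl diphenylprolinol oxazaborolidine (0.2 equiv), BH3·SMe2 (0.7 equiv), THF, −20 °C; then MeOH
Reagents that add atoms: none
Why: Corey–Bakshi–Shibata reduction: the ketone binds to the catalyst boron with the methyl-substituted alkenyl branch as the large group, so hydride is delivered to the face that gives the (R)-carbinol; 1,2-reduction is much faster than hydroboration of the trisubstituted alkene at this temperature.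

Step 4
Reactants: 7 (1R)-2,4,4-trimethylcyclohex-2-en-1-ol; 8 picolinic acid
Product: 9 (1R)-2,4,4-trimethylcyclohex-2-en-1-yl pyridine-2-carboxylate
Conditions: EDC·HCl (1.3 equiv), DMAP (0.1 equiv), CH2Cl2, 0 °C to rt
Reagents that add atoms: none
Why: Steglich-type carbodiimide esterification of a secondary allylic alcohol; no bond at the stereocentre is broken, so the configuration is retained, and the acid chloride is avoided.

Step 5
Reactants: 9 (1R)-2,4,4-trimethylcyclohex-2-en-1-yl pyridine-2-carboxylate; 5 [(E)-4-iodobut-3-en-1-yn-1-yl]trimethylsilane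
Product: 13 trimethyl{(3E)-4-[(1R)-2,6,6-trimethylcyclohex-2-en-1-yl]but-3-en-1-yn-1-yl}silane, via alkenyllithium 10 (not isolated), via Grignard reagent 11 (not isolated), via magnesium cuprate 12 (not isolated)
Conditions: 5 (2.4 equiv), t-BuLi (4.8 equiv), Et2O, −78 °C; MgBr2·OEt2 (2.5 equiv), −78 to 0 °C; CuBr·SMe2 (1.2 equiv), THF, −40 °C; then 9, −40 to 0 °C
Reagents that add atoms: none
Why: Iodine–lithium exchange on 5 and transmetalation with MgBr2 give 11 with retained E geometry, and two equivalents of 11 with CuBr·SMe2 give the cuprate 12. MgBr2 is chelated by the pyridine nitrogen and the carbonyl oxygen of 9, which turns the picolinate into a much better leaving group than a simple ester and favours the conformer with a pseudoaxial C4'–O bond. The copper of 12 adds to the alkene at C6' on the face opposite to the leaving group, giving a σ-allyl trivalent copper species, and reductive elimination forms C6'–C7' before the allyl unit can isomerise, so the alkene ends at C4'=C5'. The closest known reaction type is the copper-mediated anti SN2' substitution of secondary allylic picolinates by aryl- and alkenylmagnesium bromides with 1,3-chirality transfer. No ring is closed. The one new stereocentre, C6', is controlled by the carbinol stereocentre C4' of 9: the alkenyl group enters on the ring face opposite to the C–O bond, which converts (R)-C4' into (R)-C6'. The step needs γ over α regioselectivity, anti over syn stereospecificity and retention of the alkenyl geometry; the chelating leaving group secures the first two by accelerating the SN2' path enough to overcome the neighbouring gem-dimethyl carbon C1', and the configurational stability of alkenylcopper reagents below 0 °C secures the third.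

Step 6
Reactants: 13 trimethyl{(3E)-4-[(1R)-2,6,6-trimethylcyclohex-2-en-1-yl]but-3-en-1-yn-1-yl}silane
Product: 14 (6R)-6-[(1E)-but-1-en-3-yn-1-yl]-1,5,5-trimethylcyclohex-1-ene
Conditions: K2CO3 (0.2 equiv), MeOH, rt
Reagents that add atoms: none
Why: Base-catalysed methanolysis cleaves only the alkynyl C–Si bond; the alkenes and the non-acidic C6' centre are not affected.

Step 7
Reactants: 14 (6R)-6-[(1E)-but-1-en-3-yn-1-yl]-1,5,5-trimethylcyclohex-1-ene; 5 [(E)-4-iodobut-3-en-1-yn-1-yl]trimethylsilane
Product: 16 trimethyl{(3E,5E,7E)-6-methyl-8-[(1R)-2,6,6-trimethylcyclohex-2-en-1-yl]octa-3,5,7-trien-1-yn-1-yl}silane, via alkenylalane 15 (not isolated)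
Conditions: Me3Al (2 equiv), Cp2ZrCl2 (0.25 equiv), CH2Cl2, 0 °C to rt; evaporate; then 5 (1.1 equiv), ZnCl2 (0.5 equiv), Pd(PPh3)4 (5 mol%), THF, rt
Reagents that add atoms: trimethylaluminium, C[Al](C)C
Why: Methylalumination catalysed by Cp2ZrCl2 adds CH3 and Al syn across the terminal alkyne with aluminium on the terminal carbon, fixing the E C9'=C10' bond; the alkenylalane 15 then undergoes a Negishi coupling with the alkenyl iodide 5, assisted by ZnCl2 and catalysed by Pd(PPh3)4, with retention at both partners.

Step 8
Reactants: 16 trimethyl{(3E,5E,7E)-6-methyl-8-[(1R)-2,6,6-trimethylcyclohex-2-en-1-yl]octa-3,5,7-trien-1-yn-1-yl}silane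
Product: 17 (6R)-1,5,5-trimethyl-6-[(1E,3E,5E)-3-methylocta-1,3,5-trien-7-yn-1-yl]cyclohex-1-ene
Conditions: K2CO3 (0.2 equiv), MeOH–THF, rt, dark
Reagents that add atoms: none
Why: Same alkynyl desilylation as in step 6; the terminal trienyne is light- and air-sensitive and is used at once.

Step 9
Reactants: 17 (6R)-1,5,5-trimethyl-6-[(1E,3E,5E)-3-methylocta-1,3,5-trien-7-yn-1-yl]cyclohex-1-ene
Product: 20 (2E,4E,6E,8E)-3,7-dimethyl-9-[(1R)-2,6,6-trimethylcyclohex-2-en-1-yl]nona-2,4,6,8-tetraen-1-ol, via alkenylalane 18 (not isolated), via lithium aluminate 19 (not isolated)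
Conditions: Me3Al (2 equiv), Cp2ZrCl2 (0.25 equiv), CH2Cl2, rt; evaporate; n-BuLi (1 equiv), THF–hexane, −78 to 0 °C; (CH2O)n, rt
Reagents that add atoms: trimethylaluminium, C[Al](C)C; paraformaldehyde (as formaldehyde), C=O
Why: A second syn methylalumination sets the E C13'=C14' bond; converting the alane 18 into the more nucleophilic ate complex 19 lets the alkenyl group add to formaldehyde, which supplies C15' as the allylic alcohol.

Step 10
Reactants: 20 (2E,4E,6E,8E)-3,7-dimethyl-9-[(1R)-2,6,6-trimethylcyclohex-2-en-1-yl]nona-2,4,6,8-tetraen-1-ol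
Product: 21 {(2E,4E,6E,8E)-3,7-dimethyl-9-[(1R)-2,6,6-trimethylcyclohex-2-en-1-yl]nona-2,4,6,8-tetraen-1-yl}triphenylphosphonium bromide
Conditions: PPh3·HBr (1.05 equiv), MeOH, rt, dark
Reagents that add atoms: triphenylphosphine hydrobromide, [Br-].c1ccc(cc1)[PH+](c1ccccc1)c1ccccc1
Why: SN1-type phosphonium salt formation, standard for polyenyl allylic alcohols: the acid ionises the alcohol and triphenylphosphine captures the delocalised cation at its unhindered terminus C15'; the high phosphine concentration should outrun proton loss from C6'.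

Step 11
Reactants: 22 2,6,6-trimethylcyclohex-1-ene-1-carbaldehyde (β-cyclocitral)
Product: 23 (2,6,6-trimethylcyclohex-1-en-1-yl)methanol (β-cyclogeraniol)
Conditions: NaBH4 (0.5 equiv), MeOH, 0 °C
Reagents that add atoms: none
Why: Borohydride 1,2-reduction of a conjugated aldehyde whose β-carbon is fully substituted, so conjugate reduction does not compete.

Step 12
Reactants: 23 (2,6,6-trimethylcyclohex-1-en-1-yl)methanol
Product: 24 [(1R,6R)-2,2,6-trimethyl-7-oxabicyclo[4.1.0]heptan-1-yl]methanol
Conditions: Ti(OiPr)4 (0.2 equiv), D-(−)-diethyl tartrate (0.25 equiv), t-BuOOH (2 equiv, in decane), 4 Å molecular sieves, CH2Cl2, −20 °C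
Reagents that add atoms: tert-butyl hydroperoxide, CC(C)(C)OO
Why: Sharpless asymmetric epoxidation: the allylic alkoxide and the hydroperoxide bind to the complex formed from Ti(OiPr)4 and the tartrate, and oxygen is delivered to one face of C5=C6, which with the D-(−)-tartrate is the face giving the (5R,6R) oxirane. Both stereocentres are set together, and the sieves keep the medium dry so that the epoxy alcohol is not opened.

Step 13
Reactants: 24 [(1R,6R)-2,2,6-trimethyl-7-oxabicyclo[4.1.0]heptan-1-yl]methanol
Product: 25 (1S,6R)-2,2,6-trimethyl-7-oxabicyclo[4.1.0]heptane-1-carbaldehyde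
Conditions: nPr4N[RuO4] (5 mol%), N-methylmorpholine N-oxide (1.5 equiv), 4 Å molecular sieves, CH2Cl2, rt
Reagents that add atoms: none
Why: Ley–Griffith oxidation under neutral, anhydrous conditions gives the aldehyde without exposing the oxirane to acid; the α-carbon is quaternary, so it cannot epimerise (the descriptor changes only because the substituent priorities change).

Step 14
Reactants: 25 (1S,6R)-2,2,6-trimethyl-7-oxabicyclo[4.1.0]heptane-1-carbaldehyde; 26 diethyl (3-cyano-2-methylprop-2-en-1-yl)phosphonate
Product: 28 (2E,4E)-3-methyl-5-[(1S,6R)-2,2,6-trimethyl-7-oxabicyclo[4.1.0]heptan-1-yl]penta-2,4-dienenitrile, via phosphonate carbanion sodium salt 27 (not isolated)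
Conditions: 26 (1.3 equiv), NaH (1.25 equiv), THF, 0 °C; then 25, 0 °C to rt
Reagents that add atoms: none
Why: Horner–Wadsworth–Emmons olefination of a non-enolisable aldehyde with the allylic phosphonate anion 27; the new C7=C8 bond should be E, and the equilibrating anion should favour E at C9=C10, any 9Z isomer being removed by chromatography after step 15.

Step 15
Reactants: 28 (2E,4E)-3-methyl-5-[(1S,6R)-2,2,6-trimethyl-7-oxabicyclo[4.1.0]heptan-1-yl]penta-2,4-dienenitrile
Product: 30 (2E,4E)-3-methyl-5-[(1S,6R)-2,2,6-trimethyl-7-oxabicyclo[4.1.0]heptan-1-yl]penta-2,4-dienal, via N-aluminoimine 29 (not isolated)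
Conditions: i-Bu2AlH (1.2 equiv), CH2Cl2, −78 °C; then aq. potassium sodium tartrate (KNaC4H4O6), 0 °C to rt
Reagents that add atoms: water, O
Why: i-Bu2AlH adds once to the nitrile at −78 °C to give the N-aluminoimine 29, which is hydrolysed to the aldehyde under neutral tartrate conditions; the hindered, fully substituted oxirane should not be attacked at this temperature.

Step 16
Reactants: 30 (2E,4E)-3-methyl-5-[(1S,6R)-2,2,6-trimethyl-7-oxabicyclo[4.1.0]heptan-1-yl]penta-2,4-dienal; 26 diethyl (3-cyano-2-methylprop-2-en-1-yl)phosphonate
Product: 32 (2E,4E,6E,8E)-3,7-dimethyl-9-[(1S,6R)-2,2,6-trimethyl-7-oxabicyclo[4.1.0]heptan-1-yl]nona-2,4,6,8-tetraenenitrile, via phosphonate carbanion lithium salt 31 (not isolated)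
Conditions: 26 (1.3 equiv), LiN(SiMe3)2 (1.25 equiv), DMPU (2 equiv), THF, −78 °C; then 30, −78 to 0 °C, dark
Reagents that add atoms: none
Why: Second Horner–Wadsworth–Emmons homologation with the same phosphonate, here as its lithium salt 31 made with the non-nucleophilic amide at low temperature, because 30 is a vinylogously enolisable polyenal that should not meet a hydride base at room temperature. It forms the E C11=C12 bond and brings in C13=C14, the lithium counter-ion favouring the E olefin.

Step 17
Reactants: 32 (2E,4E,6E,8E)-3,7-dimethyl-9-[(1S,6R)-2,2,6-trimethyl-7-oxabicyclo[4.1.0]heptan-1-yl]nona-2,4,6,8-tetraenenitrile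
Product: 34 (2E,4E,6E,8E)-3,7-dimethyl-9-[(1S,6R)-2,2,6-trimethyl-7-oxabicyclo[4.1.0]heptan-1-yl]nona-2,4,6,8-tetraenal, via N-aluminoimine 33 (not isolated)
Conditions: i-Bu2AlH (1.2 equiv), CH2Cl2, −78 °C; then aq. potassium sodium tartrate (KNaC4H4O6), 0 °C to rt, dark
Reagents that add atoms: water, O
Why: Partial reduction of the nitrile to the N-aluminoimine 33 and neutral hydrolysis, as in step 15; minor 13Z aldehyde is removed at this stage.

Step 18
Reactants: 21 {(2E,4E,6E,8E)-3,7-dimethyl-9-[(1R)-2,6,6-trimethylcyclohex-2-en-1-yl]nona-2,4,6,8-tetraen-1-yl}triphenylphosphonium bromide; 34 (2E,4E,6E,8E)-3,7-dimethyl-9-[(1S,6R)-2,2,6-trimethyl-7-oxabicyclo[4.1.0]heptan-1-yl]nona-2,4,6,8-tetraenal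
Product: 36 (5R,6S,6'R)-5,6-epoxy-5,6-dihydro-β,ε-carotene, via phosphonium ylide 35 (not isolated)
Conditions: NaOMe (1.1 equiv), MeOH–CH2Cl2, 0 °C to rt, dark; then heptane, 80 °C, argon
Reagents that add atoms: none
Why: Wittig olefination: methoxide converts 21 into the ylide 35, which condenses with 34 to form C15=C15'; the central Z isomer formed alongside is the least hindered cis alkene of the chain and should equilibrate thermally to the all-E compound. The base touches neither the oxirane nor C6'.

## Compound list

1 | 1,4-bis(trimethylsilyl)buta-1,3-diyne | C[Si](C)(C)C#CC#C[Si](C)(C)C | starting material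
2 | lithium 4-(trimethylsilyl)buta-1,3-diyn-1-ide | [Li]C#CC#C[Si](C)(C)C | intermediate
3 | buta-1,3-diyn-1-yl(trimethyl)silane | C[Si](C)(C)C#CC#C | intermediate
4 | chlorobis(cyclopentadienyl)[(E)-4-(trimethylsilyl)but-1-en-3-yn-1-yl]zirconium | C[Si](C)(C)C#C/C=C/[Zr](Cl)(C1C=CC=C1)C1C=CC=C1 | intermediate
5 | [(E)-4-iodobut-3-en-1-yn-1-yl]trimethylsilane | C[Si](C)(C)C#C/C=C/I | intermediate
6 | 2,4,4-trimethylcyclohex-2-en-1-one | CC1=CC(C)(C)CCC1=O | starting material
7 | (1R)-2,4,4-trimethylcyclohex-2-en-1-ol | CC1=CC(C)(C)CC[C@H]1O | intermediate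
8 | picolinic acid | OC(=O)c1ccccn1 | starting material
9 | (1R)-2,4,4-trimethylcyclohex-2-en-1-yl pyridine-2-carboxylate | CC1=CC(C)(C)CC[C@H]1OC(=O)c2ccccn2 | intermediate
10 | [(E)-4-(trimethylsilyl)but-1-en-3-yn-1-yl]lithium | [Li]/C=C/C#C[Si](C)(C)C | intermediate
11 | [(E)-4-(trimethylsilyl)but-1-en-3-yn-1-yl]magnesium bromide | C[Si](C)(C)C#C/C=C/[Mg]Br | intermediate
12 | bromomagnesium bis[(E)-4-(trimethylsilyl)but-1-en-3-yn-1-yl]cuprate | C[Si](C)(C)C#C/C=C/[Cu-]/C=C/C#C[Si](C)(C)C.[Mg+]Br | intermediate
13 | trimethyl{(3E)-4-[(1R)-2,6,6-trimethylcyclohex-2-en-1-yl]but-3-en-1-yn-1-yl}silane | CC1=CCCC(C)(C)[C@H]1/C=C/C#C[Si](C)(C)C | intermediate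
14 | (6R)-6-[(1E)-but-1-en-3-yn-1-yl]-1,5,5-trimethylcyclohex-1-ene | CC1=CCCC(C)(C)[C@H]1/C=C/C#C | intermediate
15 | dimethyl{(1E,3E)-2-methyl-4-[(1R)-2,6,6-trimethylcyclohex-2-en-1-yl]buta-1,3-dien-1-yl}alane | CC1=CCCC(C)(C)[C@H]1/C=C/C(C)=C/[Al](C)C | intermediate
16 | trimethyl{(3E,5E,7E)-6-methyl-8-[(1R)-2,6,6-trimethylcyclohex-2-en-1-yl]octa-3,5,7-trien-1-yn-1-yl}silane | CC1=CCCC(C)(C)[C@H]1/C=C/C(C)=C/C=C/C#C[Si](C)(C)C | intermediate
17 | (6R)-1,5,5-trimethyl-6-[(1E,3E,5E)-3-methylocta-1,3,5-trien-7-yn-1-yl]cyclohex-1-ene | CC1=CCCC(C)(C)[C@H]1/C=C/C(C)=C/C=C/C#C | intermediate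
18 | {(1E,3E,5E,7E)-2,6-dimethyl-8-[(1R)-2,6,6-trimethylcyclohex-2-en-1-yl]octa-1,3,5,7-tetraen-1-yl}dimethylalane | CC1=CCCC(C)(C)[C@H]1/C=C/C(C)=C/C=C/C(C)=C/[Al](C)C | intermediate
19 | lithium butyl{(1E,3E,5E,7E)-2,6-dimethyl-8-[(1R)-2,6,6-trimethylcyclohex-2-en-1-yl]octa-1,3,5,7-tetraen-1-yl}dimethylaluminate | CC1=CCCC(C)(C)[C@H]1/C=C/C(C)=C/C=C/C(C)=C/[Al-](C)(C)CCCC.[Li+] | intermediate
20 | (2E,4E,6E,8E)-3,7-dimethyl-9-[(1R)-2,6,6-trimethylcyclohex-2-en-1-yl]nona-2,4,6,8-tetraen-1-ol ((R)-α-retinol) | CC1=CCCC(C)(C)[C@H]1/C=C/C(C)=C/C=C/C(C)=C/CO | intermediate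
21 | {(2E,4E,6E,8E)-3,7-dimethyl-9-[(1R)-2,6,6-trimethylcyclohex-2-en-1-yl]nona-2,4,6,8-tetraen-1-yl}triphenylphosphonium bromide | CC1=CCCC(C)(C)[C@H]1/C=C/C(C)=C/C=C/C(C)=C/C[P+](c2ccccc2)(c3ccccc3)c4ccccc4.[Br-] | intermediate
22 | 2,6,6-trimethylcyclohex-1-ene-1-carbaldehyde (β-cyclocitral) | CC1=C(C=O)C(C)(C)CCC1 | starting material
23 | (2,6,6-trimethylcyclohex-1-en-1-yl)methanol (β-cyclogeraniol) | CC1=C(CO)C(C)(C)CCC1 | intermediate
24 | [(1R,6R)-2,2,6-trimethyl-7-oxabicyclo[4.1.0]heptan-1-yl]methanol | OC[C@@]12O[C@]1(C)CCCC2(C)C | intermediate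
25 | (1S,6R)-2,2,6-trimethyl-7-oxabicyclo[4.1.0]heptane-1-carbaldehyde | O=C[C@@]12O[C@]1(C)CCCC2(C)C | intermediate
26 | diethyl (3-cyano-2-methylprop-2-en-1-yl)phosphonate (E/Z mixture) | CCOP(=O)(CC(C)=CC#N)OCC | starting material
27 | sodium 3-cyano-1-(diethoxyphosphoryl)-2-methylprop-2-en-1-ide | CCOP(=O)([CH-]C(C)=CC#N)OCC.[Na+] | intermediate
28 | (2E,4E)-3-methyl-5-[(1S,6R)-2,2,6-trimethyl-7-oxabicyclo[4.1.0]heptan-1-yl]penta-2,4-dienenitrile | N#C/C=C(C)/C=C/[C@@]12O[C@]1(C)CCCC2(C)C | intermediate
29 | N-(diisobutylalumanyl)imine of 30 | CC(C)C[Al](CC(C)C)N=C/C=C(C)/C=C/[C@@]12O[C@]1(C)CCCC2(C)C | intermediate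
30 | (2E,4E)-3-methyl-5-[(1S,6R)-2,2,6-trimethyl-7-oxabicyclo[4.1.0]heptan-1-yl]penta-2,4-dienal | O=C/C=C(C)/C=C/[C@@]12O[C@]1(C)CCCC2(C)C | intermediate
31 | lithium 3-cyano-1-(diethoxyphosphoryl)-2-methylprop-2-en-1-ide | CCOP(=O)([CH-]C(C)=CC#N)OCC.[Li+] | intermediate
32 | (2E,4E,6E,8E)-3,7-dimethyl-9-[(1S,6R)-2,2,6-trimethyl-7-oxabicyclo[4.1.0]heptan-1-yl]nona-2,4,6,8-tetraenenitrile | N#C/C=C(C)/C=C/C=C(C)/C=C/[C@@]12O[C@]1(C)CCCC2(C)C | intermediate
33 | N-(diisobutylalumanyl)imine of 34 | CC(C)C[Al](CC(C)C)N=C/C=C(C)/C=C/C=C(C)/C=C/[C@@]12O[C@]1(C)CCCC2(C)C | intermediate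
34 | (2E,4E,6E,8E)-3,7-dimethyl-9-[(1S,6R)-2,2,6-trimethyl-7-oxabicyclo[4.1.0]heptan-1-yl]nona-2,4,6,8-tetraenal ((5R,6S)-5,6-epoxy-5,6-dihydroretinal) | O=C/C=C(C)/C=C/C=C(C)/C=C/[C@@]12O[C@]1(C)CCCC2(C)C | intermediate
35 | {(2E,4E,6E,8E)-3,7-dimethyl-9-[(1R)-2,6,6-trimethylcyclohex-2-en-1-yl]nona-2,4,6,8-tetraen-1-ylidene}triphenylphosphorane | CC1=CCCC(C)(C)[C@H]1/C=C/C(C)=C/C=C/C(C)=C/C=P(c2ccccc2)(c3ccccc3)c4ccccc4 | intermediate
36 | (5R,6S,6'R)-5,6-epoxy-5,6-dihydro-β,ε-carotene | CC1=CCCC(C)(C)[C@H]1/C=C/C(C)=C/C=C/C(C)=C/C=C/C=C(C)/C=C/C=C(C)/C=C/[C@@]12O[C@]1(C)CCCC2(C)C | target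

## Step count and least certain steps

Total: 18 steps. Longest linear sequence: 9 steps (steps 3, 4, 5, 6, 7, 8, 9, 10 and 18, from 6 to 36).

Step 5 (key step). The attack at C6' passes one methyl group of C1', so γ-substitution may become slow. Direct substitution at C4', ionisation of the picolinate with loss of stereospecificity, or thermal decay of the alkenylcopper reagent could then compete. The fallback sets out from 6 and returns at 13. 6 is reduced with the enantiomeric (R)-oxazaborolidine and BH3·SMe2 to (1S)-2,4,4-trimethylcyclohex-2-en-1-ol F1. A Johnson–Claisen rearrangement (triethyl orthoacetate, catalytic propionic acid, 140 °C) transfers the carbinol chirality suprafacially to C6' and gives ethyl 2-[(1R)-2,6,6-trimethylcyclohex-2-en-1-yl]acetate F2, in which C6' is β and not α to the carbonyl group. i-Bu2AlH at −78 °C gives 2-[(1R)-2,6,6-trimethylcyclohex-2-en-1-yl]acetaldehyde F3. Addition of lithium (trimethylsilyl)acetylide gives 4-(trimethylsilyl)-1-[(1R)-2,6,6-trimethylcyclohex-2-en-1-yl]but-3-yn-2-ol F4. Mesylation and elimination with DBU give 13.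

Step 12. Oxygen transfer to a tetrasubstituted alkene is slow, so incomplete face selection or opening of the product promoted by Ti(OiPr)4 may lower the enantiomeric purity. The fallback sets out from 23 and returns at 24. 23 is epoxidised with m-CPBA and NaHCO3 to racemic (2,2,6-trimethyl-7-oxabicyclo[4.1.0]heptan-1-yl)methanol F5. F5 is esterified with (S)-2-methoxy-2-phenylacetic acid (EDC·HCl, DMAP) and the diastereomeric esters are separated by chromatography or crystallisation. The ester of the wanted enantiomer, [(1R,6R)-2,2,6-trimethyl-7-oxabicyclo[4.1.0]heptan-1-yl]methyl (2S)-2-methoxy-2-phenylacetate F6, is cleaved with K2CO3 in MeOH to 24.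

Step 14 (the same concern applies to step 16). The allylic phosphonate anion equilibrates between its E and Z forms, so stereocontrol at the trisubstituted C9=C10 bond may be incomplete and the isomers hard to separate. The fallback sets out from 25 and returns at 30. Takai olefination of 25 (CrCl2, CHI3, THF) gives (1S,6R)-1-[(E)-2-iodoethenyl]-2,2,6-trimethyl-7-oxabicyclo[4.1.0]heptane F7. Syn hydroboration of but-2-yn-1-ol catalysed by CuCl and Xantphos (B2pin2, MeOH, NaOtBu) gives (2Z)-3-(4,4,5,5-tetramethyl-1,3,2-dioxaborolan-2-yl)but-2-en-1-ol F8. Suzuki–Miyaura coupling of F7 with F8 (Pd(PPh3)4, aq. K3PO4, THF) gives the geometrically defined (2E,4E)-3-methyl-5-[(1S,6R)-2,2,6-trimethyl-7-oxabicyclo[4.1.0]heptan-1-yl]penta-2,4-dien-1-ol F9. MnO2 oxidises F9 to 30.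

Step 10. Acid ionises the allylic alcohol to a polyenyl cation, which may lose the C6' proton or scramble alkene geometry before the phosphine captures it. The fallback sets out from 17 and 34 and returns at 36 without any allylic cation. Takai olefination of 34 gives (1S,6R)-1-[(1E,3E,5E,7E,9E)-10-iodo-3,7-dimethyldeca-1,3,5,7,9-pentaen-1-yl]-2,2,6-trimethyl-7-oxabicyclo[4.1.0]heptane F10. The alane 18 is made from 17 as in the first stage of step 9 and freed from excess Me3Al in vacuo. Negishi coupling of 18 with F10 (ZnCl2, Pd(PPh3)4, THF) forms the C14'–C15' bond with retention and gives 36 directly, bypassing steps 9, 10 and 18.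

Step 18. The ylide may give a large share of the 15-Z isomer, and the heating needed to equilibrate it stresses the vinyl oxirane. The fallback sets out from 20 and returns at 36. An Appel reaction (CBr4, PPh3, −20 °C) gives (6R)-6-[(1E,3E,5E,7E)-9-bromo-3,7-dimethylnona-1,3,5,7-tetraen-1-yl]-1,5,5-trimethylcyclohex-1-ene F11. A Michaelis–Becker reaction with NaP(O)(OEt)2 gives diethyl {(2E,4E,6E,8E)-3,7-dimethyl-9-[(1R)-2,6,6-trimethylcyclohex-2-en-1-yl]nona-2,4,6,8-tetraen-1-yl}phosphonate F12. The E-selective Horner–Wadsworth–Emmons reaction of F12 with 34 (KOtBu, THF, −30 °C) gives 36.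

## Further compounds

F1 | step 5 | (1S)-2,4,4-trimethylcyclohex-2-en-1-ol | CC1=CC(C)(C)CC[C@@H]1O
F2 | step 5 | ethyl 2-[(1R)-2,6,6-trimethylcyclohex-2-en-1-yl]acetate | CC1=CCCC(C)(C)[C@H]1CC(=O)OCC
F3 | step 5 | 2-[(1R)-2,6,6-trimethylcyclohex-2-en-1-yl]acetaldehyde | CC1=CCCC(C)(C)[C@H]1CC=O
F4 | step 5 | 4-(trimethylsilyl)-1-[(1R)-2,6,6-trimethylcyclohex-2-en-1-yl]but-3-yn-2-ol (both carbinol epimers) | CC1=CCCC(C)(C)[C@H]1CC(O)C#C[Si](C)(C)C
F5 | step 12 | rac-(2,2,6-trimethyl-7-oxabicyclo[4.1.0]heptan-1-yl)methanol | OCC12OC1(C)CCCC2(C)C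
F6 | step 12 | [(1R,6R)-2,2,6-trimethyl-7-oxabicyclo[4.1.0]heptan-1-yl]methyl (2S)-2-methoxy-2-phenylacetate | CO[C@H](C(=O)OC[C@@]12O[C@]1(C)CCCC2(C)C)c1ccccc1
F7 | step 14 | (1S,6R)-1-[(E)-2-iodoethenyl]-2,2,6-trimethyl-7-oxabicyclo[4.1.0]heptane | I/C=C/[C@@]12O[C@]1(C)CCCC2(C)C
F8 | step 14 | (2Z)-3-(4,4,5,5-tetramethyl-1,3,2-dioxaborolan-2-yl)but-2-en-1-ol | C/C(B1OC(C)(C)C(C)(C)O1)=C\CO
F9 | step 14 | (2E,4E)-3-methyl-5-[(1S,6R)-2,2,6-trimethyl-7-oxabicyclo[4.1.0]heptan-1-yl]penta-2,4-dien-1-ol | OC/C=C(C)/C=C/[C@@]12O[C@]1(C)CCCC2(C)C
F10 | step 10 | (1S,6R)-1-[(1E,3E,5E,7E,9E)-10-iodo-3,7-dimethyldeca-1,3,5,7,9-pentaen-1-yl]-2,2,6-trimethyl-7-oxabicyclo[4.1.0]heptane | I/C=C/C=C(C)/C=C/C=C(C)/C=C/[C@@]12O[C@]1(C)CCCC2(C)C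
F11 | step 18 | (6R)-6-[(1E,3E,5E,7E)-9-bromo-3,7-dimethylnona-1,3,5,7-tetraen-1-yl]-1,5,5-trimethylcyclohex-1-ene | CC1=CCCC(C)(C)[C@H]1/C=C/C(C)=C/C=C/C(C)=C/CBr
F12 | step 18 | diethyl {(2E,4E,6E,8E)-3,7-dimethyl-9-[(1R)-2,6,6-trimethylcyclohex-2-en-1-yl]nona-2,4,6,8-tetraen-1-yl}phosphonate | CC1=CCCC(C)(C)[C@H]1/C=C/C(C)=C/C=C/C(C)=C/CP(=O)(OCC)OCC
A1 | alternative 1 | tert-butyl 2-chloro-3,3-dimethyl-7-oxooctanoate (racemic) | CC(=O)CCCC(C)(C)C(Cl)C(=O)OC(C)(C)C
A2 | alternative 1 | tert-butyl (1S,6R)-2,2,6-trimethyl-7-oxabicyclo[4.1.0]heptane-1-carboxylate | CC(C)(C)OC(=O)[C@@]12O[C@]1(C)CCCC2(C)C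
A3 | alternative 2 | {[(2E)-3,7-dimethylocta-2,6-dien-1-yl]sulfonyl}benzene ((E)-geranyl phenyl sulfone) | CC(C)=CCC/C(C)=C/CS(=O)(=O)c1ccccc1
A4 | alternative 2 | {[(1R)-2,6,6-trimethylcyclohex-2-en-1-yl]methanesulfonyl}benzene (α-cyclogeranyl phenyl sulfone) | CC1=CCCC(C)(C)[C@H]1CS(=O)(=O)c2ccccc2
A5 | alternative 3 | (2,6,6-trimethylcyclohex-1-en-1-yl)methanol (β-cyclogeraniol) | CC1=C(CO)C(C)(C)CCC1
A6 | alternative 3 | [(1R,6R)-2,2,6-trimethyl-7-oxabicyclo[4.1.0]heptan-1-yl]methanol | OC[C@@]12O[C@]1(C)CCCC2(C)C
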